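**Retrosynthetic overview**

1. No ring is constructed: rings A (resorcinol), B (guaiacyl) and C (catechol) are bought as O‑benzylated benzaldehydes, and only the two links between them are made.
2. Key disconnection, the stilbene C=C: ring A aldehyde 1, brominated to 2, is joined to ring B aldehyde 3, whose N–H hydrazone 4 acts as a benzylic carbanion equivalent. Two carbonyl carbons are united with loss of N2 and water to give E‑stilbene 5.
3. Second disconnection, the Ar–CH2 bond: the C–Br carbon of 5 is joined to the carbonyl carbon of ring C aldehyde 6 through its hydrazone 7 (Ni(cod)2/PMe3, loss of N2), giving 8.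
4. Last operation: the five benzyl groups of 8 are removed, leaving the methyl ether and the E‑alkene, to give Gnetupendin B 9.

Assumption: Gnetupendin B has no stereocentre, so "single enantiomer" is read as the single geometric isomer, the E‑alkene; 1, 3 and 6 are taken as catalogue compounds.

**Step 1**
Reactants: 1 3,5-bis(benzyloxy)benzaldehyde
Product: 2 3,5-bis(benzyloxy)-2-bromobenzaldehyde
Conditions: NBS (1.05 equiv), MeCN, 0 °C to rt
Reagents that add atoms: N-bromosuccinimide, O=C1CCC(=O)N1Br
Why: Electrophilic aromatic bromination goes to C2, which is para to one benzyloxy group, ortho to the other and less hindered than C4 between the two ethers (the same selectivity as the NBS bromination of 3,5-dimethoxybenzaldehyde), and one equivalent of NBS avoids 2,6-dibromination.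

**Step 2**
Reactants: 2 3,5-bis(benzyloxy)-2-bromobenzaldehyde; 3 4-(benzyloxy)-3-methoxybenzaldehyde
Product: 5 1,5-bis(benzyloxy)-3-[(E)-2-(4-(benzyloxy)-3-methoxyphenyl)ethenyl]-2-bromobenzene, via ring B hydrazone 4 (not isolated)
Conditions: 3 (1.2 equiv), N2H4·H2O (1.2 equiv), THF, rt, 1 h; then 2, [Ru(p-cymene)Cl2]2 (2.5 mol%), dmpe (5 mol%), KOtBu (50 mol%), CsF (50 mol%), THF, 45 to 60 °C; crude product stirred with I2 (2 mol%), CH2Cl2, rt
Reagents that add atoms: none
Why: Hydrazone-mediated carbonyl–carbonyl reductive cross-coupling olefination under divalent ruthenium catalysis: hydrazone 4 bound to ruthenium delivers its former aldehyde carbon as a carbanion equivalent to the aldehyde carbon of 2 through a six-membered transition state, and base-induced E1cB-type loss of N2 and hydroxide gives the thermodynamically preferred E-alkene (the I2 treatment converges any Z isomer to E), while the aryl bromide and benzyl ethers are inert.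

**Step 3**
Reactants: 5 1,5-bis(benzyloxy)-3-[(E)-2-(4-(benzyloxy)-3-methoxyphenyl)ethenyl]-2-bromobenzene; 6 3,4-bis(benzyloxy)benzaldehyde
Product: 8 1,5-bis(benzyloxy)-2-[3,4-bis(benzyloxy)benzyl]-3-[(E)-2-(4-(benzyloxy)-3-methoxyphenyl)ethenyl]benzene (penta-O-benzyl Gnetupendin B), via ring C hydrazone 7 (not isolated)
Conditions: 6 (1.5 equiv), N2H4·H2O (1.5 equiv), THF, rt, 1 h, then 4 Å MS; then 5, Ni(cod)2 (10 mol%), PMe3 (20 mol%), DBU (2 equiv), THF, 60 °C
Reagents that add atoms: none
Why: Ni(cod)2/PMe3-catalysed denitrogenative cross-coupling of an aldehyde hydrazone with an aryl bromide (Wolff–Kishner-type carbanion-equivalent coupling): the C–Br bond of 5 adds oxidatively to zerovalent nickel, hydrazone 7 is N-bound and deprotonated by DBU, and loss of N2 with C–Ni bond formation followed by reductive elimination gives the diarylmethane, the small PMe3 ligand accommodating the two ortho substituents and the E-alkene staying untouched.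

**Step 4**
Reactants: 8 penta-O-benzyl Gnetupendin B
Product: 9 Gnetupendin B
Conditions: BCl3 (10 equiv), C6HMe5 (15 equiv), CH2Cl2, −78 °C; then H2O
Reagents that add atoms: none
Why: Lewis-acid cleavage of aryl benzyl ethers with a non-basic cation scavenger: BCl3 at −78 °C breaks the five O–benzyl bonds much faster than the O–methyl bond, and pentamethylbenzene traps every benzyl cation so that neither the stilbene nor the electron-rich rings are C-benzylated and the E-geometry is kept.

**Compound list**

1 | 3,5-bis(benzyloxy)benzaldehyde | O=Cc1cc(OCc2ccccc2)cc(OCc2ccccc2)c1 | starting material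
2 | 3,5-bis(benzyloxy)-2-bromobenzaldehyde | O=Cc1cc(OCc2ccccc2)cc(OCc2ccccc2)c1Br | intermediate
3 | 4-(benzyloxy)-3-methoxybenzaldehyde (O-benzylvanillin) | COc1cc(C=O)ccc1OCc1ccccc1 | starting material
4 | (E)-[4-(benzyloxy)-3-methoxybenzylidene]hydrazine (ring B hydrazone) | COc1cc(/C=N/N)ccc1OCc1ccccc1 | intermediate
5 | 1,5-bis(benzyloxy)-3-[(E)-2-(4-(benzyloxy)-3-methoxyphenyl)ethenyl]-2-bromobenzene | COc1cc(/C=C/c2cc(OCc3ccccc3)cc(OCc3ccccc3)c2Br)ccc1OCc1ccccc1 | intermediate
6 | 3,4-bis(benzyloxy)benzaldehyde | O=Cc1ccc(OCc2ccccc2)c(OCc2ccccc2)c1 | starting material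
7 | (E)-[3,4-bis(benzyloxy)benzylidene]hydrazine (ring C hydrazone) | N/N=C/c1ccc(OCc2ccccc2)c(OCc2ccccc2)c1 | intermediate
8 | 1,5-bis(benzyloxy)-2-[3,4-bis(benzyloxy)benzyl]-3-[(E)-2-(4-(benzyloxy)-3-methoxyphenyl)ethenyl]benzene | COc1cc(/C=C/c2cc(OCc3ccccc3)cc(OCc3ccccc3)c2Cc2ccc(OCc3ccccc3)c(OCc3ccccc3)c2)ccc1OCc1ccccc1 | intermediate
9 | Gnetupendin B, 4-(3,4-dihydroxybenzyl)-5-[(E)-2-(4-hydroxy-3-methoxyphenyl)ethenyl]benzene-1,3-diol | COc1cc(/C=C/c2cc(O)cc(O)c2Cc2ccc(O)c(O)c2)ccc1O | target

**Step count and risk**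

Total step count: 4. Longest linear sequence: 4 steps (1 → 2 → 5 → 8 → 9); 3 and 6 are used as bought.

The three steps most likely to fail are 2, 3 and 4.

Step 2 (olefination): the risks are azine formation, Wolff–Kishner reduction of 4, or arrest at the carbinol. The fallback sets out from 3, with 2 as partner, and returns at 5. Aldehyde 3 is condensed with TsNHNH2 (MeOH, rt) to N-tosylhydrazone F1. Heating F1 with 2 and Cs2CO3 in dioxane at 110 °C releases aryldiazomethane F2 in the flask. Its nucleophilic diazo carbon adds to the aldehyde of 2, and a 1,2-hydride shift with loss of N2 gives deoxybenzoin F3. NaBH4 (MeOH/THF, 0 °C) gives racemic carbinol F4, which is also what the main reaction gives if the elimination stalls. TsOH (cat.) in toluene at 80 °C dehydrates F4 to E-stilbene 5 under thermodynamic control. The reversed polarity of the ring B aldehyde carbon is kept, but no transition metal is involved.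

Step 3 (hydrazone arylation): the risks are the doubly ortho-substituted, electron-rich bromide and binding of the stilbene to nickel. The fallback sets out from 5 and 6 and returns at 8, and makes ring A the nucleophile. Bromide 5 undergoes Br–Li exchange (n-BuLi, THF, −78 °C) to aryllithium F5. This is quenched with B(OiPr)3 and hydrolysed with aqueous NH4Cl to boronic acid F6. Aldehyde 6 is condensed with TsNHNH2 (MeOH, rt) to N-tosylhydrazone F7. Heating F6 and F7 with K2CO3 in dioxane at 110 °C generates aryldiazomethane F8, which is captured at boron. A 1,2-aryl shift with loss of N2 and protodeboronation of the benzylic boronic acid gives 8. This is a metal-free reductive coupling of a tosylhydrazone and a boronic acid, so no oxidative addition at the hindered C–Br bond is needed. A route through the diarylcarbinol and ionic deoxygenation is avoided because the benzylic cation would cyclise onto the ortho-styryl group.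

Step 4 (debenzylation): the risks are loss of the methyl ether after boron chelation or acid damage to the stilbene. The fallback sets out from 8 and returns at 9, and replaces Lewis-acid cleavage by reductive silyl transfer. Compound 8 with Et3SiH (10 equiv), Pd(OAc)2 (10 mol%) and Et3N in CH2Cl2 at rt loses its benzyl groups as toluene, without H2 gas, and gives pentakis(triethylsilyl) ether F9. TBAF/AcOH in THF at 0 °C then frees the five phenols to give 9.

**Further compounds**

F1 | step 2 | N'-[(E)-4-(benzyloxy)-3-methoxybenzylidene]-4-methylbenzenesulfonohydrazide | COc1cc(/C=N/NS(=O)(=O)c2ccc(C)cc2)ccc1OCc1ccccc1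
F2 | step 2 | 1-(benzyloxy)-4-(diazomethyl)-2-methoxybenzene | COc1cc(C=[N+]=[N-])ccc1OCc1ccccc1
F3 | step 2 | 1-[3,5-bis(benzyloxy)-2-bromophenyl]-2-[4-(benzyloxy)-3-methoxyphenyl]ethan-1-one | COc1cc(CC(=O)c2cc(OCc3ccccc3)cc(OCc3ccccc3)c2Br)ccc1OCc1ccccc1
F4 | step 2 | racemic 1-[3,5-bis(benzyloxy)-2-bromophenyl]-2-[4-(benzyloxy)-3-methoxyphenyl]ethan-1-ol | COc1cc(CC(O)c2cc(OCc3ccccc3)cc(OCc3ccccc3)c2Br)ccc1OCc1ccccc1
F5 | step 3 | {2,4-bis(benzyloxy)-6-[(E)-2-(4-(benzyloxy)-3-methoxyphenyl)ethenyl]phenyl}lithium | COc1cc(/C=C/c2cc(OCc3ccccc3)cc(OCc3ccccc3)c2[Li])ccc1OCc1ccccc1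
F6 | step 3 | {2,4-bis(benzyloxy)-6-[(E)-2-(4-(benzyloxy)-3-methoxyphenyl)ethenyl]phenyl}boronic acid | COc1cc(/C=C/c2cc(OCc3ccccc3)cc(OCc3ccccc3)c2B(O)O)ccc1OCc1ccccc1
F7 | step 3 | N'-[(E)-3,4-bis(benzyloxy)benzylidene]-4-methylbenzenesulfonohydrazide | Cc1ccc(S(=O)(=O)N/N=C/c2ccc(OCc3ccccc3)c(OCc3ccccc3)c2)cc1
F8 | step 3 | 1,2-bis(benzyloxy)-4-(diazomethyl)benzene | [N-]=[N+]=Cc1ccc(OCc2ccccc2)c(OCc2ccccc2)c1
F9 | step 4 | pentakis-O-(triethylsilyl) Gnetupendin B | COc1cc(/C=C/c2cc(O[Si](CC)(CC)CC)cc(O[Si](CC)(CC)CC)c2Cc2ccc(O[Si](CC)(CC)CC)c(O[Si](CC)(CC)CC)c2)ccc1O[Si](CC)(CC)CC
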